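**Strategy.** Numbering: spiro C6, ring B C1–C5 (C2 Br, C3 Cl and C15), ring A C7–C11 (C7=C14, C9 OAc, C10 Br, C11 gem-dimethyl). Ring A with C11, C14 and the C9 oxygen plus the chain C1–C2–C3–C15 is (R)-3-hydroxy-β-ionone; only C4 and C5 are missing. Light turns the ionone into its α-pyran, which ties O to C7 and C3 and locks C6=C1–C2=C3 s-cis. A Diels–Alder reaction with phenyl vinyl sulfone then closes ring B through C3–C4 and C5–C6, sets the spiro centre and places oxygen on C3 cis to C7. This temporary C7–O–C3 bridge later steers C2–Br, C3–Cl and C10–Br and is cleaved to C7=C14.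

Key step: step 2

Remark (assumption): (R)-3-hydroxy-β-ionone (1) is taken as a purchasable apocarotenoid building block (the C13 end group of zeaxanthin, made on scale from (4R,6R)-actinol); phenyl vinyl sulfone is a catalogue reagent. Names of intermediates use the target numbering given above ("chamigrane" = the 1,1,5,9-tetramethylspiro[5.5]undecane skeleton).

**Step 1**
Reactants: 1 (R)-3-hydroxy-β-ionone
Product: 3 α-pyran (7S,8aS)-2,5,5,8a-tetramethyl-6,7,8,8a-tetrahydro-5H-chromen-7-ol, via Z-dienone 2 (not isolated)
Conditions: hν (Pyrex, λ > 300 nm), THF, 20 °C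
Reagents that add atoms: none
Why: E to Z photoisomerisation of the enone followed by thermal oxa-6π electrocyclisation of 2 should give the 2H-pyran, and because this ring closure is reversible the new centre C7 is set under thermodynamic control with the pseudo-axial C14 methyl trans to the equatorial C9 hydroxyl.

**Step 2**
Reactants: 3 α-pyran; 4 phenyl vinyl sulfone
Product: 5 bridged sulfone (3S,6S,7S,9S)-3,7-epoxy-4-(phenylsulfonyl)chamigr-1-en-9-ol (both C4 epimers)
Conditions: toluene, BHT (cat.), 12 kbar, 40 °C
Reagents that add atoms: none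
Why: Normal-demand [4+2] cycloaddition in which the electron-rich cyclic 1-oxy-diene C6=C1–C2=C3 of pyran 3 (in equilibrium with 2) adds the vinyl sulfone suprafacially, forming C3–C4 and C5–C6 in one operation. The closest known reaction type is the Diels–Alder reaction of 2H-pyrans (oxa-6π valence tautomers of Z-dienones) with electron-poor alkenes, together with the cycloaddition construction of a chamigrene spiro centre next to the gem-dimethyl carbon. Ring B (C1–C6) is closed by intermolecular cycloaddition across the 1,4-termini C3 and C6, which turns the pyran into a 2-oxabicyclo[2.2.2]octene carrying the O–C7 bridge. C6 and C3 are set together by the diene face: the sulfone approaches anti to the pseudo-axial C14 methyl on C7 (flanked by the syn axial C11 methyl), and C7 itself sits trans to the equatorial C9 hydroxyl by reversible ring closure, so the (R)-carbinol fixes the absolute sense of C6 (C5 anti to C14, bridge oxygen on C3 cis to C7). The step needs regioselectivity (CH2 terminus to C6, sulfonyl carbon C4 to C3), which the largest HOMO coefficient of the 1-oxygenated diene at C6 and the smaller CH2 terminus at the congested C6 should secure; the C4 epimer ratio does not matter because step 3 erases that centre.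

**Step 3**
Reactants: 5 bridged sulfone
Product: 6 diene diol (6S,7S,9S)-chamigra-1,3-diene-7,9-diol
Conditions: SmI2, HMPA, THF, 0 °C → rt
Reagents that add atoms: none
Why: Julia-type reductive elimination, in which SmI2 cleaves the C4–S bond and the C4 organosamarium expels the β-oxygen on C3, should open the bridge at C3–O only, erase the C4 centre and leave C6 and C7 (now a tertiary alcohol) untouched.

**Step 4**
Reactants: 6 diene diol
Product: 7 ene diol (6S,7S,9S)-chamigr-2-ene-7,9-diol
Conditions: H2 (70 bar), (naphthalene)Cr(CO)3 (10 mol%), THF, 45 °C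
Reagents that add atoms: none
Why: Chromium tricarbonyl-catalysed 1,4-hydrogenation of the s-cis locked 1,3-diene adds hydrogen to C1 and C4 only, which should leave the single alkene at C2=C3 with no new stereocentre.

**Step 5**
Reactants: 7 ene diol
Product: 8 bromo ether (2R,3R,6S,7S,9S)-2-bromo-3,7-epoxychamigran-9-ol
Conditions: NBS, CH2Cl2, 0 °C
Reagents that add atoms: N-bromosuccinimide, O=C1CCC(=O)N1Br
Why: Bromoetherification (the α-terpineol to 2-bromo-1,8-cineole reaction type): the C7 hydroxyl can reach only the tertiary C3 and only from the ring B face that carries C7, so oxygen adds to C3 cis to C7 and the bromonium-derived bromide on C2 ends anti to it.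

**Step 6**
Reactants: 8 bromo ether
Product: 9 bridged ketone (2R,3R,6S,7S)-2-bromo-3,7-epoxychamigran-9-one
Conditions: Dess–Martin periodinane, CH2Cl2, rt
Reagents that add atoms: none
Why: Dess–Martin oxidation of the only oxidisable group, the secondary C9 alcohol, whose stereocentre has by now passed its information to C6, C7, C3 and C2.

**Step 7**
Reactants: 9 bridged ketone
Product: 11 dibromo ketone (2R,3R,6S,7S,10R)-2,10-dibromo-3,7-epoxychamigran-9-one, via silyl enol ether 10 (not isolated)
Conditions: LiN(iPr)2, Me3SiCl, THF, −78 °C; NBS, THF, −78 → 0 °C; Et3N (cat.), CH2Cl2, rt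
Reagents that add atoms: N-bromosuccinimide, O=C1CCC(=O)N1Br
Why: Kinetic enolisation with in situ silylation and bromination of the silyl enol ether should occur at C10 (distal to the β-oxygen on C7 and away from the bridge atoms C3/C4 that shield C8), and base-catalysed epimerisation through the bromo enol should deliver the equatorial C10 bromide, which avoids the syn-axial contact with C5 on the rigid ring A chair.

**Step 8**
Reactants: 11 dibromo ketone
Product: 13 enone (2R,3R,6R,10R)-2,10-dibromo-3-chlorochamigr-7-en-9-one, via bromohydrin enone 12 (not isolated)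
Conditions: HCl (4 M in dioxane), CH2Cl2, 0 °C → rt
Reagents that add atoms: hydrogen chloride, Cl
Why: Acid-promoted retro-oxa-Michael opening of the β-alkoxy ketone at C7–O gives the enone and tertiary bromohydrin 12, whose ionisation with neighbouring-group participation by the anti C2 bromine lets chloride open the bromonium ion at the tertiary C3, so C3–Cl should form with net retention (cis to C7, trans to C2–Br) while acid does not enolise towards the brominated C10.

**Step 9**
Reactants: 13 enone
Product: 15 β,γ-unsaturated ketone (2R,3R,6R,10R)-2,10-dibromo-3-chlorochamigr-7(14)-en-9-one, via dienol ether 14 (not isolated)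
Conditions: HC(OEt)3, TsOH (cat.), dioxane, rt; then oxalic acid, THF–H2O, 0 °C
Reagents that add atoms: water, O
Why: Acid-catalysed dienol ether formation can use only the γ-hydrogens on C14 (C6 is quaternary), and kinetic α-protonation at C8 on mild hydrolysis should give the deconjugated ketone with the exocyclic C7=C14 alkene, as in the steroid 3-alkoxy-3,5-diene to 5-en-3-one conversion, without touching C10.

**Step 10**
Reactants: 15 β,γ-unsaturated ketone
Product: 16 bromohydrin (2R,3R,6R,9S,10R)-2,10-dibromo-3-chlorochamigr-7(14)-en-9-ol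
Conditions: LiBH(s-Bu)3, THF, −78 °C; H2O
Reagents that add atoms: none
Why: Bulky-hydride reduction should attack the C9 carbonyl from the equatorial direction of the ring A chair with C10–Br equatorial and C5 axial (the axial path is blocked by the axial C11 methyl), giving the axial C9 alcohol cis to the C10 bromide.

**Step 11**
Reactants: 16 bromohydrin
Product: 17 target acetate (2R,3R,6R,9S,10R)-2,10-dibromo-3-chlorochamigr-7(14)-en-9-yl acetate
Conditions: Ac2O, pyridine, DMAP (cat.), CH2Cl2, rt
Reagents that add atoms: acetic anhydride, CC(=O)OC(C)=O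
Why: DMAP-catalysed acylation of the hindered axial secondary alcohol proceeds at oxygen, so C9 keeps its configuration.

**Compound list**
1 | (R)-3-hydroxy-β-ionone, (E)-4-[(4R)-4-hydroxy-2,6,6-trimethylcyclohex-1-en-1-yl]but-3-en-2-one | CC1=C(/C=C/C(C)=O)C(C)(C)C[C@H](O)C1 | starting material
2 | Z-dienone, (Z)-4-[(4R)-4-hydroxy-2,6,6-trimethylcyclohex-1-en-1-yl]but-3-en-2-one | CC1=C(/C=C\C(C)=O)C(C)(C)C[C@H](O)C1 | intermediate
3 | α-pyran, (7S,8aS)-2,5,5,8a-tetramethyl-6,7,8,8a-tetrahydro-5H-chromen-7-ol (8a-methyl trans to the hydroxyl) | C[C@@]12OC(C)=CC=C1C(C)(C)C[C@H](O)C2 | intermediate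
4 | phenyl vinyl sulfone | C=CS(=O)(=O)c1ccccc1 | starting material
5 | bridged sulfone, (3S,6S,7S,9S)-3,7-epoxy-4-(phenylsulfonyl)chamigr-1-en-9-ol, oxygen bridge C3–O–C7, C5 anti to C14, both C4 epimers | C[C@]1(O3)C[C@@H](O)CC(C)(C)[C@@]12CC(S(=O)(=O)c4ccccc4)[C@]3(C)C=C2 | intermediate
6 | diene diol, (6S,7S,9S)-chamigra-1,3-diene-7,9-diol | C[C@]1(O)C[C@@H](O)CC(C)(C)[C@@]12CC=C(C)C=C2 | intermediate
7 | ene diol, (6S,7S,9S)-chamigr-2-ene-7,9-diol | C[C@]1(O)C[C@@H](O)CC(C)(C)[C@@]12CCC(C)=CC2 | intermediate
8 | bromo ether, (2R,3R,6S,7S,9S)-2-bromo-3,7-epoxychamigran-9-ol (C2–Br anti to the bridge oxygen) | C[C@]1(O3)C[C@@H](O)CC(C)(C)[C@@]12CC[C@]3(C)[C@H](Br)C2 | intermediate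
9 | bridged ketone, (2R,3R,6S,7S)-2-bromo-3,7-epoxychamigran-9-one | C[C@]1(O3)CC(=O)CC(C)(C)[C@@]12CC[C@]3(C)[C@H](Br)C2 | intermediate
10 | silyl enol ether, (2R,3R,6S,7S)-2-bromo-3,7-epoxy-9-(trimethylsilyloxy)chamigr-9-ene | C[C@]1(O3)CC(O[Si](C)(C)C)=CC(C)(C)[C@@]12CC[C@]3(C)[C@H](Br)C2 | intermediate
11 | dibromo ketone, (2R,3R,6S,7S,10R)-2,10-dibromo-3,7-epoxychamigran-9-one (C10–Br equatorial, cis to C1 on ring A) | C[C@]1(O3)CC(=O)[C@H](Br)C(C)(C)[C@@]12CC[C@]3(C)[C@H](Br)C2 | intermediate
12 | bromohydrin enone, (2R,3R,6R,10R)-2,10-dibromo-3-hydroxychamigr-7-en-9-one | CC1=CC(=O)[C@H](Br)C(C)(C)[C@@]12CC[C@@](C)(O)[C@H](Br)C2 | intermediate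
13 | enone, (2R,3R,6R,10R)-2,10-dibromo-3-chlorochamigr-7-en-9-one | CC1=CC(=O)[C@H](Br)C(C)(C)[C@@]12CC[C@@](C)(Cl)[C@H](Br)C2 | intermediate
14 | dienol ether, (2R,3R,6R,10R)-2,10-dibromo-3-chloro-9-ethoxychamigra-7(14),8-diene | C=C1C=C(OCC)[C@H](Br)C(C)(C)[C@@]12CC[C@@](C)(Cl)[C@H](Br)C2 | intermediate
15 | β,γ-unsaturated ketone, (2R,3R,6R,10R)-2,10-dibromo-3-chlorochamigr-7(14)-en-9-one | C=C1CC(=O)[C@H](Br)C(C)(C)[C@@]12CC[C@@](C)(Cl)[C@H](Br)C2 | intermediate
16 | bromohydrin, (2R,3R,6R,9S,10R)-2,10-dibromo-3-chlorochamigr-7(14)-en-9-ol | C=C1C[C@H](O)[C@H](Br)C(C)(C)[C@@]12CC[C@@](C)(Cl)[C@H](Br)C2 | intermediate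
17 | (2R,3R,6R,9S,10R)-2,10-dibromo-3-chlorochamigr-7(14)-en-9-yl acetate | C=C1C[C@H](OC(C)=O)[C@H](Br)C(C)(C)[C@@]12CC[C@@](C)(Cl)[C@H](Br)C2 | target

**Totals.** Total step count: 11. Longest linear sequence: 11 steps (1 → 17).

**Steps most likely to fail**

1. Step 2. The cycloaddition may be too slow at the congested diene terminus C6 (next to the quaternary C11), so that thermal drift of the pyran/dienone pair or polymerisation of the sulfone outruns it. Fallback, setting out from 3 and returning at 7: nitroethylene (distilled from commercial 2-nitroethanol over phthalic anhydride; benzene, 20 °C), a far more reactive two-carbon dienophile with the same regiochemical and facial preference, should give the nitro adduct 3,7-epoxy-4-nitrochamigr-1-en-9-ol F1. Radical denitration (Bu3SnH, AIBN, toluene, 110 °C) then gives the unsubstituted bridged allylic ether 3,7-epoxychamigr-1-en-9-ol F2. Dissolving-metal hydrogenolysis of the allylic C3–O bond (Li, EtNH2, t-BuOH, −78 °C), with protonation of the allyl anion at the less substituted C1, gives 7.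

2. Step 7. Regiocontrol of the enolisation may be lost (deprotonation at C8 followed by β-elimination of the bridge oxygen), or the epimerisation at C10 may stay incomplete. Fallback, setting out from 9 and returning at 13: the bridge is opened first with HCl under the conditions of step 8, giving 2-bromo-3-chlorochamigr-7-en-9-one F3, in which C10 is the only enolisable position next to the carbonyl. Acid-mediated α′-bromination with phenyltrimethylammonium tribromide in THF then gives 13 together with its C10 epimer. The two are separated and the unwanted epimer is recycled by LiBr-mediated epimerisation, so in this variant the C10 configuration rests on separation and no longer on the bridge.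

3. Step 8. Stereochemical fidelity at C3 may be lost (capture of an open cation, transfer of the bromonium bromine to chloride, or a 1,2-bromine shift), and the α-bromo ketone may epimerise under acid. Fallback, setting out from 11 and returning at 13: the cascade is divided. TsOH (cat.) in benzene at 50 °C effects only the retro-oxa-Michael opening, and bromohydrin enone 12 is isolated. The tertiary alcohol is then converted into the chloride under aprotic Lewis-acid conditions (Me3SiCl, InCl3 (cat.), CH2Cl2, −20 °C), again through the bromine-bridged cation. This fallback forms no compound beyond those already listed.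

**Further compounds**
F1 | step 2 | nitro adduct, (3S,6S,7S,9S)-3,7-epoxy-4-nitrochamigr-1-en-9-ol (both C4 epimers) | C[C@]1(O3)C[C@@H](O)CC(C)(C)[C@@]12CC([N+](=O)[O-])[C@]3(C)C=C2
F2 | step 2 | bridged allylic ether, (3R,6S,7S,9S)-3,7-epoxychamigr-1-en-9-ol | C[C@]1(O3)C[C@@H](O)CC(C)(C)[C@@]12CC[C@]3(C)C=C2
F3 | step 7 | enone, (2R,3R,6S)-2-bromo-3-chlorochamigr-7-en-9-one | CC1=CC(=O)CC(C)(C)[C@@]12CC[C@@](C)(Cl)[C@H](Br)C2
F0 | step 8 | none | none
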